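**Plan** (benzofuran numbering O1, C2, C3, C3a, C4–C7, C7a; side chain C1'–C3' on C5)

- Retrosynthetic cuts, in order: C5–C1' (aryl bromide plus an (S)-lactic Weinreb amide, the C1' carbinol going back to a ketone); then C2–C3 of the dihydrofuran ring; then the O1–CH2 ether bond (phenol plus 3,4-dimethoxybenzyl chloride).
- Forward: ring A comes ready-made from 2'-hydroxy-3'-methoxyacetophenone (brominated at C5, O-benzylated). The dihydrofuran ring is closed by carbene C–H insertion, and the three-carbon chain is joined last.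
- Enabling feature: the C2–H bond is benzylic to the dimethoxyphenyl ring and α to O1, hence hydridic. The O1–C7a–C3a edge of ring A holds it 1,5 to C3, whose acetyl carbonyl can be turned (hydrazone, then diazo) into a carbene.
- Stereochemistry: C3 (S) from the chiral dirhodium catalyst (cis adduct). C2 is then equilibrated by acid to the trans (2S) isomer. C2' (S) comes from ethyl (S)-lactate, and C1' (R) from chelation-controlled reduction of the α-hydroxy ketone.
- Helpers: hydrazone/diazo group (leaves as N2), bromine at C5 (exchanged for lithium), TBS ether (removed before the reduction).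

Key step: step 4

Remark (assumption): the sense of induction of the phthalimido-carboxylate dirhodium catalysts is assigned by analogy with related benzylic-ether insertions. The S-series catalyst is taken to give the (2R)-configured cis adduct; should the sense prove opposite, the mirror-image catalyst is used and nothing else changes.

**Step 1**
Reactants: 1 1-(2-hydroxy-3-methoxyphenyl)ethan-1-one
Product: 2 1-(5-bromo-2-hydroxy-3-methoxyphenyl)ethan-1-one
Conditions: NBS (1.05 equiv), CH3CN, 0 °C to rt
Reagents that add atoms: N-bromosuccinimide, O=C1CCC(=O)N1Br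
Why: Electrophilic aromatic bromination; the free phenol directs to its para position (both ortho positions are occupied), which is also meta to the acetyl group, so a single regioisomer is expected.

**Step 2**
Reactants: 2 1-(5-bromo-2-hydroxy-3-methoxyphenyl)ethan-1-one; 3 4-(chloromethyl)-1,2-dimethoxybenzene
Product: 4 1-[5-bromo-2-[(3,4-dimethoxyphenyl)methoxy]-3-methoxyphenyl]ethan-1-one
Conditions: K2CO3, KI (cat.), DMF, 60 °C
Reagents that add atoms: none
Why: Williamson ether synthesis (SN2 at a benzylic chloride with iodide catalysis); carbonate is basic enough for the hydrogen-bonded ortho-acyl phenol and leaves the methyl ketone alone.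

**Step 3**
Reactants: 4 1-[5-bromo-2-[(3,4-dimethoxyphenyl)methoxy]-3-methoxyphenyl]ethan-1-one
Product: 5 [1-[5-bromo-2-[(3,4-dimethoxyphenyl)methoxy]-3-methoxyphenyl]ethylidene]hydrazine
Conditions: N2H4·H2O (10 equiv), AcOH (cat.), EtOH, 80 °C
Reagents that add atoms: hydrazine monohydrate, NN.O
Why: Hydrazone formation by condensation of the aryl methyl ketone with excess hydrazine, the excess suppressing azine formation; the C=N geometry is immaterial because it is lost in the diazo compound.

**Step 4**
Reactants: 5 [1-[5-bromo-2-[(3,4-dimethoxyphenyl)methoxy]-3-methoxyphenyl]ethylidene]hydrazine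
Product: 7 (2R,3S)-5-bromo-2-(3,4-dimethoxyphenyl)-7-methoxy-3-methyl-2,3-dihydro-1-benzofuran (2,3-cis), via diazoalkane 6 (not isolated)
Conditions: MnO2 (8 equiv), CH2Cl2, 0 °C, filtration through Celite; filtrate added slowly to Rh2(S-PTAD)4 [dirhodium tetrakis((S)-(1-adamantyl)(N-phthalimido)acetate)] (1 mol %), CH2Cl2, −20 °C to rt
Reagents that add atoms: none
Why: MnO2 dehydrogenates the hydrazone to the aryl(methyl)diazomethane 6, from which the dirhodium tetracarboxylate expels N2 to give a rhodium-bound donor/donor carbene at C3; this carbon takes up the hydridic C2–H of the benzyl ether in a concerted but asynchronous, hydride-transfer-like insertion that forms the C2–C3 bond. The closest known reaction type is the dirhodium-catalysed intramolecular C–H insertion of donor/donor carbenes generated in the flask from hydrazones of 2-(benzyloxy)aryl ketones, which gives 2,3-disubstituted 2,3-dihydrobenzofurans. The dihydrofuran ring closes as a 1,5-insertion, the carbene carbon and the C–H carbon being linked through C3a, C7a and O1 so that a five-membered ring results. C2 and C3 are both new: their cis relationship should follow from the compact insertion transition state that places the C2 aryl group and the C3 methyl group on the same face, and the absolute configuration (3S, hence 2R) from the chiral pocket of the phthalimido-carboxylate ligands. The step needs insertion to outrun the 1,2-hydride shift from the methyl group (which would give a styrene) and azine formation; this is secured by the low electrophilicity of the donor/donor carbene, by the strong activation of the C2–H bond (α to O1 and benzylic to an electron-rich ring), and by the low diazo concentration kept through slow addition.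

**Step 5**
Reactants: 7 (2R,3S)-5-bromo-2-(3,4-dimethoxyphenyl)-7-methoxy-3-methyl-2,3-dihydro-1-benzofuran
Product: 8 (2S,3S)-5-bromo-2-(3,4-dimethoxyphenyl)-7-methoxy-3-methyl-2,3-dihydro-1-benzofuran (2,3-trans)
Conditions: CF3CO2H (10 vol %), CH2Cl2 (dilute), 0 °C to rt
Reagents that add atoms: none
Why: Acid-mediated epimerisation under thermodynamic control by reversible SN1 heterolysis of the benzylic C2–O1 bond: the cation, stabilised by the para-methoxy group of the dimethoxyphenyl ring, recloses onto the phenol to the more stable trans isomer, so C2 goes from R to S while C3, not part of the ionising bond, keeps its S configuration.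

**Step 6**
Reactants: 9 ethyl (2S)-2-hydroxypropanoate
Product: 10 (2S)-2-hydroxy-N-methoxy-N-methylpropanamide
Conditions: MeNH(OMe)·HCl, i-PrMgCl, THF, −20 to 0 °C
Reagents that add atoms: N,O-dimethylhydroxylamine hydrochloride, CNOC.Cl
Why: Weinreb amide formation by aminolysis of the ester with the chloromagnesium amide; the hydroxyl is present as its magnesium alkoxide, so the α-stereocentre from the chiral pool is not enolised.

**Step 7**
Reactants: 10 (2S)-2-hydroxy-N-methoxy-N-methylpropanamide
Product: 11 (2S)-2-[(tert-butyldimethylsilyl)oxy]-N-methoxy-N-methylpropanamide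
Conditions: TBSCl, imidazole, DMF, rt
Reagents that add atoms: tert-butyldimethylsilyl chloride, CC(C)(C)[Si](C)(C)Cl
Why: Silyl ether protection of the secondary alcohol, giving a base-stable group that tolerates the organolithium step.

**Step 8**
Reactants: 8 (2S,3S)-5-bromo-2-(3,4-dimethoxyphenyl)-7-methoxy-3-methyl-2,3-dihydro-1-benzofuran; 11 (2S)-2-[(tert-butyldimethylsilyl)oxy]-N-methoxy-N-methylpropanamide
Product: 14 (2S)-2-[(tert-butyldimethylsilyl)oxy]-1-[(2S,3S)-2-(3,4-dimethoxyphenyl)-7-methoxy-3-methyl-2,3-dihydro-1-benzofuran-5-yl]propan-1-one, via aryllithium 12 (not isolated), via lithium hemiaminal alkoxide 13 (not isolated)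
Conditions: n-BuLi (1.05 equiv), THF, −78 °C; then 11, −78 to −40 °C; AcOH quench at −78 °C
Reagents that add atoms: none
Why: Bromine–lithium exchange followed by Weinreb ketone synthesis; exchange at −78 °C is faster than deprotonation at C2, and the chelated tetrahedral adduct prevents over-addition and enolisation, so the lactate stereocentre is retained.

**Step 9**
Reactants: 14 (2S)-2-[(tert-butyldimethylsilyl)oxy]-1-[(2S,3S)-2-(3,4-dimethoxyphenyl)-7-methoxy-3-methyl-2,3-dihydro-1-benzofuran-5-yl]propan-1-one
Product: 15 (2S)-1-[(2S,3S)-2-(3,4-dimethoxyphenyl)-7-methoxy-3-methyl-2,3-dihydro-1-benzofuran-5-yl]-2-hydroxypropan-1-one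
Conditions: HF·pyridine, pyridine, THF, 0 °C to rt
Reagents that add atoms: none
Why: Fluoride-driven cleavage of the silyl ether under buffered, base-free conditions, which should neither enolise the α-hydroxy ketone nor ionise the C2–O1 bond.

**Step 10**
Reactants: 15 (2S)-1-[(2S,3S)-2-(3,4-dimethoxyphenyl)-7-methoxy-3-methyl-2,3-dihydro-1-benzofuran-5-yl]-2-hydroxypropan-1-one
Product: 16 (1R,2S)-1-[(2S,3S)-2-(3,4-dimethoxyphenyl)-7-methoxy-3-methyl-2,3-dihydro-1-benzofuran-5-yl]propane-1,2-diol
Conditions: Zn(BH4)2, Et2O, −30 to 0 °C; aq. NH4Cl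
Reagents that add atoms: none
Why: Chelation-controlled (Cram-chelate) reduction of an α-hydroxy ketone: zinc bridges the carbonyl and hydroxyl oxygens in a five-membered chelate and hydride enters from the face of the α-hydrogen, opposite the methyl group, which should set C1' as R, anti to the (S) hydroxyl at C2'.

**Compound list**

1 | 1-(2-hydroxy-3-methoxyphenyl)ethan-1-one | CC(=O)c1cccc(OC)c1O | starting material
2 | 1-(5-bromo-2-hydroxy-3-methoxyphenyl)ethan-1-one | CC(=O)c1cc(Br)cc(OC)c1O | intermediate
3 | 4-(chloromethyl)-1,2-dimethoxybenzene (3,4-dimethoxybenzyl chloride) | COc1ccc(CCl)cc1OC | starting material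
4 | 1-[5-bromo-2-[(3,4-dimethoxyphenyl)methoxy]-3-methoxyphenyl]ethan-1-one | CC(=O)c1cc(Br)cc(OC)c1OCc1ccc(OC)c(OC)c1 | intermediate
5 | [1-[5-bromo-2-[(3,4-dimethoxyphenyl)methoxy]-3-methoxyphenyl]ethylidene]hydrazine (hydrazone of 4; C=N geometry immaterial) | CC(=NN)c1cc(Br)cc(OC)c1OCc1ccc(OC)c(OC)c1 | intermediate
6 | 5-bromo-1-(1-diazoethyl)-2-[(3,4-dimethoxyphenyl)methoxy]-3-methoxybenzene | CC(=[N+]=[N-])c1cc(Br)cc(OC)c1OCc1ccc(OC)c(OC)c1 | intermediate
7 | (2R,3S)-5-bromo-2-(3,4-dimethoxyphenyl)-7-methoxy-3-methyl-2,3-dihydro-1-benzofuran (2,3-cis) | COc1ccc([C@@H]2Oc3c(OC)cc(Br)cc3[C@@H]2C)cc1OC | intermediate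
8 | (2S,3S)-5-bromo-2-(3,4-dimethoxyphenyl)-7-methoxy-3-methyl-2,3-dihydro-1-benzofuran (2,3-trans) | COc1ccc([C@H]2Oc3c(OC)cc(Br)cc3[C@@H]2C)cc1OC | intermediate
9 | ethyl (2S)-2-hydroxypropanoate (ethyl (S)-lactate) | CCOC(=O)[C@H](C)O | starting material
10 | (2S)-2-hydroxy-N-methoxy-N-methylpropanamide | CON(C)C(=O)[C@H](C)O | intermediate
11 | (2S)-2-[(tert-butyldimethylsilyl)oxy]-N-methoxy-N-methylpropanamide | CON(C)C(=O)[C@H](C)O[Si](C)(C)C(C)(C)C | intermediate
12 | [(2S,3S)-2-(3,4-dimethoxyphenyl)-7-methoxy-3-methyl-2,3-dihydro-1-benzofuran-5-yl]lithium | COc1ccc([C@H]2Oc3c(OC)cc([Li])cc3[C@@H]2C)cc1OC | intermediate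
13 | lithium alkoxide of the tetrahedral adduct of 12 and 11 (configuration at the new carbinol carbon undefined and immaterial) | COc1ccc([C@H]2Oc3c(OC)cc(C(O[Li])(N(C)OC)[C@H](C)O[Si](C)(C)C(C)(C)C)cc3[C@@H]2C)cc1OC | intermediate
14 | (2S)-2-[(tert-butyldimethylsilyl)oxy]-1-[(2S,3S)-2-(3,4-dimethoxyphenyl)-7-methoxy-3-methyl-2,3-dihydro-1-benzofuran-5-yl]propan-1-one | COc1ccc([C@H]2Oc3c(OC)cc(C(=O)[C@H](C)O[Si](C)(C)C(C)(C)C)cc3[C@@H]2C)cc1OC | intermediate
15 | (2S)-1-[(2S,3S)-2-(3,4-dimethoxyphenyl)-7-methoxy-3-methyl-2,3-dihydro-1-benzofuran-5-yl]-2-hydroxypropan-1-one | COc1ccc([C@H]2Oc3c(OC)cc(C(=O)[C@H](C)O)cc3[C@@H]2C)cc1OC | intermediate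
16 | (1R,2S)-1-[(2S,3S)-2-(3,4-dimethoxyphenyl)-7-methoxy-3-methyl-2,3-dihydro-1-benzofuran-5-yl]propane-1,2-diol | COc1ccc([C@H]2Oc3c(OC)cc([C@@H](O)[C@H](C)O)cc3[C@@H]2C)cc1OC | target

**Step count and risks**

Total steps: 10. Longest linear sequence: 8 steps (steps 1–5 and 8–10, from 1 to 16).

Steps most likely to fail:

**Step 4.** The methyl-bearing carbene may rearrange by 1,2-hydride shift to a styrene, or couple with unreacted diazo compound to an azine, faster than it inserts; the catalyst may also discriminate the two faces poorly next to the ether flanked by the 7-methoxy group. The fallback sets out from 4, returns to the route at 8 and also bypasses step 5.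
- The acetyl group of 4 would be rearranged by oxidative 1,2-aryl migration with the trivalent iodine reagent PhI(OAc)2 (HC(OMe)3, cat. H2SO4, MeOH) to methyl 2-[5-bromo-2-[(3,4-dimethoxyphenyl)methoxy]-3-methoxyphenyl]acetate F1.
- Regitz diazo transfer (4-acetamidobenzenesulfonyl azide, DBU, CH3CN) would give methyl 2-[5-bromo-2-[(3,4-dimethoxyphenyl)methoxy]-3-methoxyphenyl]-2-diazoacetate F2.
- The donor/acceptor carbene from F2 has no β-hydrogen and cannot undergo the hydride shift. With Rh2(R-PTTL)4 (dirhodium tetrakis[N-phthaloyl-(R)-tert-leucinate]) it would insert into the same benzylic C–H bond to give the cis ester methyl (2S,3R)-5-bromo-2-(3,4-dimethoxyphenyl)-7-methoxy-2,3-dihydro-1-benzofuran-3-carboxylate F3.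
- NaOMe in MeOH would epimerise C3, now α to the ester, to the trans ester methyl (2S,3S)-5-bromo-2-(3,4-dimethoxyphenyl)-7-methoxy-2,3-dihydro-1-benzofuran-3-carboxylate F4.
- LiAlH4 (THF, 0 °C) would give [(2S,3R)-5-bromo-2-(3,4-dimethoxyphenyl)-7-methoxy-2,3-dihydro-1-benzofuran-3-yl]methanol F5.
- TsCl in pyridine would give [(2S,3R)-5-bromo-2-(3,4-dimethoxyphenyl)-7-methoxy-2,3-dihydro-1-benzofuran-3-yl]methyl 4-methylbenzenesulfonate F6.
- LiBHEt3 (THF) would reduce F6 to the methyl compound 8.

**Step 5.** The ring-opened benzylic cation may lose the C3 proton and be reprotonated, which would erode the C3 configuration, or it may alkylate a second electron-rich ring. The fallback sets out from 7 and returns at 8 without any new compound (F0). C2 would be epimerised through a radical instead of a cation, by thiol-catalysed radical-chain hydrogen-atom transfer (polarity-reversal catalysis: catalytic tri-tert-butoxysilanethiol, di-tert-butyl hyponitrite as initiator, PhCF3, 60 °C). The thiyl radical should reversibly abstract the weak, hydridic C2–H (α to O1 and benzylic) and the thiol return hydrogen to the planar radical. The mixture should then drift to the more stable trans isomer without a cation from which C3 could lose its proton.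

**Step 10.** Incomplete zinc chelation by the electron-rich aryl ketone would let an open transition state compete, giving poor facial selectivity and the syn (1'S) diol. The fallback sets out from 14 and returns at 16. The carbinol centre would be set under catalyst control before desilylation. Noyori-type asymmetric transfer hydrogenation of 14 with RuCl[(S,S)-TsDPEN](p-cymene) in HCO2H/Et3N should give (1R,2S)-2-[(tert-butyldimethylsilyl)oxy]-1-[(2S,3S)-2-(3,4-dimethoxyphenyl)-7-methoxy-3-methyl-2,3-dihydro-1-benzofuran-5-yl]propan-1-ol F7. Bu4NF in THF would then free the diol 16.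

**Further compounds**

F1 | step 4 | methyl 2-[5-bromo-2-[(3,4-dimethoxyphenyl)methoxy]-3-methoxyphenyl]acetate | COC(=O)Cc1cc(Br)cc(OC)c1OCc1ccc(OC)c(OC)c1
F2 | step 4 | methyl 2-[5-bromo-2-[(3,4-dimethoxyphenyl)methoxy]-3-methoxyphenyl]-2-diazoacetate | COC(=O)C(=[N+]=[N-])c1cc(Br)cc(OC)c1OCc1ccc(OC)c(OC)c1
F3 | step 4 | methyl (2S,3R)-5-bromo-2-(3,4-dimethoxyphenyl)-7-methoxy-2,3-dihydro-1-benzofuran-3-carboxylate (2,3-cis) | COc1ccc([C@H]2Oc3c(OC)cc(Br)cc3[C@H]2C(=O)OC)cc1OC
F4 | step 4 | methyl (2S,3S)-5-bromo-2-(3,4-dimethoxyphenyl)-7-methoxy-2,3-dihydro-1-benzofuran-3-carboxylate (2,3-trans) | COc1ccc([C@H]2Oc3c(OC)cc(Br)cc3[C@@H]2C(=O)OC)cc1OC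
F5 | step 4 | [(2S,3R)-5-bromo-2-(3,4-dimethoxyphenyl)-7-methoxy-2,3-dihydro-1-benzofuran-3-yl]methanol | COc1ccc([C@H]2Oc3c(OC)cc(Br)cc3[C@@H]2CO)cc1OC
F6 | step 4 | [(2S,3R)-5-bromo-2-(3,4-dimethoxyphenyl)-7-methoxy-2,3-dihydro-1-benzofuran-3-yl]methyl 4-methylbenzenesulfonate | COc1ccc([C@H]2Oc3c(OC)cc(Br)cc3[C@@H]2COS(=O)(=O)c2ccc(C)cc2)cc1OC
F0 | step 5 | none | none
F7 | step 10 | (1R,2S)-2-[(tert-butyldimethylsilyl)oxy]-1-[(2S,3S)-2-(3,4-dimethoxyphenyl)-7-methoxy-3-methyl-2,3-dihydro-1-benzofuran-5-yl]propan-1-ol | COc1ccc([C@H]2Oc3c(OC)cc([C@@H](O)[C@H](C)O[Si](C)(C)C(C)(C)C)cc3[C@@H]2C)cc1OC
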